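**Retrosynthetic overview**
1. No C–C bond is made: rings A–D, all 19 carbons and the stereocentres C3, C4, C5, C6, C8, C9 and C13 are bought as gibberellic acid 1, a cheap fermentation product.
2. C2–O bond (key): a suprafacial 1,3-shift of the lactone carboxylate of 1 from C10 to C2 gives iso-lactone 2, which sets the 2α oxygen trans to the 3β-OH and moves the alkene to C1=C10.
3. Lactone 2 is opened at its acyl–oxygen bond to the hydroxy diacid 3, which frees the 2α-OH.
4. C10–O bond (key, last): Markovnikov hydrolactonisation of the C19 acid of 3 across C1=C10 re-forms the 19,10-lactone of target 4 and sets C10.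
5. Ring order: carbocyclic rings A, B, C, D are pre-formed; the lactone ring is re-sited to C2 (step 1), opened (step 2) and re-formed on C10 (step 3).

Assumption: the SMILES decodes to the natural gibberellin series with a trans 2α,3β-diol, i.e. the C2 epimer of the natural 2β,3β,13-trihydroxy 19,10-lactone gibberellin; here α is the face of the lactone bridge and β the face of the C18 methyl and the 3-OH.

**Step 1**
Reactants: 1 gibberellic acid (GA3; 3β,13-dihydroxy-20-norgibberella-1,16-diene-7,19-dioic acid 19,10α-lactone)
Product: 2 iso-gibberellic acid (3β,13-dihydroxy-20-norgibberella-1(10),16-diene-7,19-dioic acid 19,2α-lactone)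
Conditions: NaOH (1.5 equiv, 0.02 M aq), H2O, 20 °C, 1 h (HPLC control); then 1 M HCl, 0 °C, pH 3, EtOAc
Reagents that add atoms: none
Why: Base-promoted allylic lactone rearrangement (intramolecular SN2′-type 1,3-transposition, the long-known GA3 to iso-GA3 isomerisation): the carboxylate is tethered to the α face of C4, so the new C2–O bond can only form on the α face, trans to the untouched 3β-OH, while the alkene moves to the more substituted C1=C10 position.

**Step 2**
Reactants: 2 iso-gibberellic acid
Product: 3 2α,3β,13-trihydroxy-20-norgibberella-1(10),16-diene-7,19-dioic acid (free hydroxy diacid)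
Conditions: NaOH (4 equiv, 0.5 M aq), H2O, Ar, 20 °C, 16 h; then 1 M HCl, 0 °C, pH 3–3.5, n-BuOH/EtOAc extraction without heating; used at once
Reagents that add atoms: sodium hydroxide, [Na+].[OH-] (the hydroxide oxygen becomes the second oxygen of the C19 carboxyl group)
Why: Saponification by acyl–oxygen cleavage of the strained bridged γ-lactone: hydroxide attacks C19 and the C2–O bond is not touched, so C2 keeps its α configuration, and once the C19 group is a carboxylate the β-hydroxy acid is no longer prone to C3 epimerisation by retro-aldol reaction.

**Step 3**
Reactants: 3 2α,3β,13-trihydroxy-20-norgibberella-1(10),16-diene-7,19-dioic acid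
Product: 4 2α,3β,13-trihydroxy-20-norgibberell-16-ene-7,19-dioic acid 19,10α-lactone (target)
Conditions: hν (254 nm, low-pressure mercury lamp, quartz), p-xylene (sensitiser, 10 vol %), degassed MeCN, 0.005 M, 15–20 °C
Reagents that add atoms: none
Why: Proposed new method: triplet-sensitised photoprotonative hydrolactonisation — energy transfer from triplet p-xylene twists the C1=C10 bond (endocyclic in six-membered ring A) into a strained trans-cyclohexene-like species basic enough to be protonated at C1 by the substrate's own carboxylic acid (Markovnikov), and the resulting C10 tertiary cation/C19 carboxylate ion pair collapses on the α face, the only face the C4-tethered carboxylate can reach, forming the C10–O bond with the natural C10 configuration, while the exocyclic C16=C17 bond relaxes by free twisting and is not protonated (as the isopropenyl group of limonene is spared); the closest known reaction type is the Kropp–Marshall xylene-sensitised photoprotonation of cyclohexenes with intermolecular Markovnikov addition of alcohols or acetic acid.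

**Compound list**
1 | gibberellic acid (GA3), 3β,13-dihydroxy-20-norgibberella-1,16-diene-7,19-dioic acid 19,10α-lactone | C=C1C[C@]23C[C@@]1(O)CC[C@H]2[C@@]12C=C[C@H](O)[C@@](C)(C(=O)O1)[C@H]2[C@@H]3C(=O)O | starting material
2 | iso-gibberellic acid, 3β,13-dihydroxy-20-norgibberella-1(10),16-diene-7,19-dioic acid 19,2α-lactone | C=C1C[C@]23C[C@@]1(O)CC[C@H]2C1=C[C@@H]4[C@H](O)[C@@](C)(C(=O)O4)[C@H]1[C@@H]3C(=O)O | intermediate
3 | 2α,3β,13-trihydroxy-20-norgibberella-1(10),16-diene-7,19-dioic acid | C=C1C[C@]23C[C@@]1(O)CC[C@H]2C1=C[C@@H](O)[C@H](O)[C@@](C)(C(=O)O)[C@H]1[C@@H]3C(=O)O | intermediate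
4 | 2α,3β,13-trihydroxy-20-norgibberell-16-ene-7,19-dioic acid 19,10α-lactone | C=C1C[C@]23C[C@@]1(O)CC[C@H]2[C@@]12C[C@@H](O)[C@H](O)[C@@](C)(C(=O)O1)[C@H]2[C@@H]3C(=O)O | target

**Totals**
Total step count: 3. Longest linear sequence: 3 steps (1 → 2 → 3 → 4).

**Steps most likely to fail**

Step 3 (the proposed new step). It can fail if the ring-fused C1=C10 bond does not twist far enough to be protonated. It can also fail if the C10 cation loses a proton from C5 or C9, or is captured on the β face by the C7 acid or the 3β-OH, or if 3 closes back to 2 in the dark (recovered 2 can be recycled through step 2). The fallback uses known chemistry, sets out from 3 and comes back at 4. Phenylselenolactonisation of 3 with N-(phenylseleno)phthalimide and catalytic camphorsulfonic acid in MeCN/CH2Cl2 at 0 °C adds anti across C1=C10 (carboxylate oxygen on C10 α, selenium on C1 β). This gives 1β-(phenylselanyl)-2α,3β,13-trihydroxy-20-norgibberell-16-ene-7,19-dioic acid 19,10α-lactone F1. Its C–Se bond is then cleaved with Bu3SnH and catalytic AIBN in toluene at 100 °C to give 4; the radical conditions spare the exocyclic alkene.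

Step 2. Free 3 is a pre-organised cis-1,3 hydroxy acid that may relactonise to 2 on acidification, and it is very polar and hard to extract. The fallback sets out from 2 and comes back at 4 without ever liberating free 3. Compound 2 is saponified as before, the solution is brought to pH 7.5–8 with CO2/NaHCO3 rather than acidified, and I2/KI is added at 0 °C in the dark. The C19 carboxylate is then trapped at once by iodolactonisation (anti addition) as 1β-iodo-2α,3β,13-trihydroxy-20-norgibberell-16-ene-7,19-dioic acid 19,10α-lactone F2. This is acidified promptly to pH 3, because the trans-diaxial iodohydrin would close to an epoxide in base, and extracted. Radical deiodination with Bu3SnH and catalytic AIBN in THF/toluene at 70 °C gives 4.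

Step 1. Elimination to the diene diacid (gibberellenic acid) or premature lactone hydrolysis may erode the yield. The fallback sets out from 1 and comes back at 2 by a base-free, metal-catalysed isomerisation with the zerovalent palladium complex Pd(PPh3)4 (5 mol %) in THF at 20–40 °C. The allylic lactone ionises to a π-allyl palladium carboxylate with the metal on the β face, and the tethered carboxylate returns to C2 on the α face under thermodynamic control. No new compound is made (F0).

**Further compounds**
F1 | step 3 | 1β-(phenylselanyl)-2α,3β,13-trihydroxy-20-norgibberell-16-ene-7,19-dioic acid 19,10α-lactone | C=C1C[C@]23C[C@@]1(O)CC[C@H]2[C@@]12[C@H]([Se]c4ccccc4)[C@@H](O)[C@H](O)[C@@](C)(C(=O)O1)[C@H]2[C@@H]3C(=O)O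
F2 | step 2 | 1β-iodo-2α,3β,13-trihydroxy-20-norgibberell-16-ene-7,19-dioic acid 19,10α-lactone | C=C1C[C@]23C[C@@]1(O)CC[C@H]2[C@@]12[C@H](I)[C@@H](O)[C@H](O)[C@@](C)(C(=O)O1)[C@H]2[C@@H]3C(=O)O
F0 | step 1 | none | none
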